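## Structural features

The target is a germacranolide: a ten-membered carbocycle (C1–C10) with a ketone at C1, a methyl (C14) on C10, a 4,5-epoxide whose C4 also carries the methyl C15, and a butenolide (O–C6, C7=C11, C12=O) fused across C6–C7. C11 carries the acetoxymethyl carbon C13 and C8 carries a 3-methylbut-2-enoate (senecioate). There are five stereocentres: C4, C5 and C6 are contiguous, C8 is separated from C6 only by the sp2 carbon C7, and C10 is remote and sits next to the C1 ketone, so it can epimerise. The epoxide is cis with respect to the ring (C3 and C6 on the same side), which means the C4–O bond and a leaving group on C5 must be anti at the moment of closure. Fragile elements are the epoxide (acid, and base through the acidic γ-proton H6 of the butenolide), the allylic acetate and senecioate (SN2', acyl transfer), and C10–H. The real difficulty is the medium ring together with the dense C4–C8 array: a tetrasubstituted olefin flanked by three allylic C–O bonds. The key step exploits the 1,6-relationship of C4 and C9: because C4 bears both oxygen and the one-carbon branch C15, bonding C15 to C9 as a ketone turns the ring into the perimeter of a bicyclo[4.4.1]undecane. Its halves are a 2-alkoxytropone (C4–C9 plus C15) and a 2-oxygenated diene (C3, C2, C1, C10), and the leftover C5–C8 diene is the handle for all later oxygenation.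

## Logic of the disconnections

30 to 28 (through 29): the O–C5 bond of the epoxide is cut, leaving a tertiary C4 hydroxyl and an activated C5 oxygen. The epoxide is the most labile group, so it is made last. The forward step needs inversion at C5, so the C5 oxygen must sit on the face opposite to the final epoxide oxygen, and the base must not touch H6.

28 to 27: the C1 ketone and the 4,5-diol are re-masked (C–O bonds of a ketal and of an arylidene acetal). Both come off in one acidic operation, which must be faster than enolisation towards C10.

27 to 25 (through 26): the lactone O6–C12 bond and the C13–OAc bond are cut, and O6 is reconnected to C7 as a 6,7-epoxide with C11=C13 as an acrylate olefin. One SN2' event then delivers the acetate, the C7=C11 olefin and the free C6 oxygen. The forward step must leave the C6–O bond untouched and must reach the olefin geometry that can lactonise.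

25 to 24 to 23: the senecioate C–O bond is cut, then the C8–H bond (ketone). Acylation before lactonisation prevents the C8 oxygen from competing for C12. The reduction must place the C8 hydroxyl cis to the epoxide oxygen.

23 to 22: both C–O bonds of the 6,7-epoxide are cut, giving a cis-enone. The forward epoxidation must choose the ketone-activated olefin over the acrylate and the ring face trans to the C5 oxygen.

22 to 19 and 21, 19 to 18, 21 to 20: the C7–C11 bond is cut (cross-coupling), then C7–I and C–Sn. This attaches C11, C12 and C13 in one piece at the enone α-carbon. The coupling must tolerate a hindered α-iodoenone.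

18 to 17 to 16 to 15 to 14: the C8 oxidation level is adjusted and the three C15–H bonds are traced back to a C15 ester through the tosylate and the alcohol. This is the price of using C15 as a bridge. It demands a hydride displacement at a neopentyl-type carbon and accepts a temporary over-reduction at C8.

14 to 13: the acetal C–O5 bond is cut, returning the 4-methoxybenzyl ether on O4. The protecting group is thus moved, not removed, in one oxidation.

13 to 11 (through 12): the ester O–C15 bond is cut and C15 is rejoined to C9. The ten-membered ring becomes the perimeter of a bicycle, and the C8 ketone and C5 hydroxyl become a 5,8-peroxide. Forward, the base must take H8, not H5, and methoxide must attack only the bridging ketone.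

11 to 10: the C5–O and C8–O bonds are cut, back to the cyclic diene. Singlet oxygen must add on the face of the C15 bridge.

10 to 9 to 7 to 6: the ketal C–O bonds, the C10–H bond (epimerisation) and the O–Si bond are cut. The ketalisation doubles as the resolution. The protonation must be kinetic and face-selective.

6 to 3 and 5: the C3–C4 and C9–C10 bonds are cut, the key [6+4] disconnection. Two skeletal bonds, one ring and three stereocentres arise together. The forward step needs regio-, peri- and exo selectivity.

3 to 1 and 2, 5 to 4: the O–CH2Ar and O–Si bonds are cut, back to commercial materials.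

## Other disconnections considered

Alternative 1: Grob fragmentation across a temporary C4–C8 bond.
- Cut: C4 and C8 are joined across the ring; C4=C5 and the C8 carbonyl are traded for a C5 sulfonate and a C8 alkoxide.
- Forward key step: with C4–C8 still in place, the C8 alkoxide expels the antiperiplanar C5 mesylate as C4–C8 breaks, giving the ten-membered (Z)-enone A1.
- In favour: the fragmentation is stereospecific, the Z olefin is what a cis epoxide needs, and C15 is a real methyl from the start. The C1 ketal, the C6 oxygen and C10 are already present.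
- Against here: the C4 oxygen has to come from a late epoxidation of a trisubstituted olefin in a flexible ring. The fused precursor with four or five stereocentres must be built first. C7 is a bare methylene next to a β-silyloxy ketone that is prone to elimination.
- Comparison: on structure the alternative is better, because nothing has to be spent on converting an ester into the C15 methyl. On mechanism it is also better defined than a cycloaddition with open regio- and periselectivity. The chosen plan is better in fixing the C4 oxygen and the C5 and C8 oxygens from a rigid bicycle. Step economy is judged equal.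

Alternative 2: nitrile oxide cycloaddition as a ring-closing masked aldol.
- Cut: C7–C8 and O–C6, with the β-hydroxy ketone C6–OH/C8=O hidden in an isoxazoline.
- Forward key step: hypochlorite oxidation of a C8 oxime function generates the nitrile oxide A2, which adds across the terminal C6=C7 vinyl group (carbon to C7, oxygen to C6) to give the isoxazoline-bridged carbocycle A3.
- In favour: the epoxide, C10 and the C1 ketal are installed on an open chain by reagent-controlled chemistry before the ring exists. The dipole is expected to add anti to the epoxide oxygen, and C7 ends up activated for attaching C11.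
- Against here: closing a ten-membered ring by dipolar cycloaddition competes with nitrile oxide dimerisation and needs high dilution. The labile epoxide must then survive N–O cleavage and the whole butenolide construction. C8 still needs a stereoselective reduction.
- Comparison: on structure the alternative is better (convergent, and no corrective epimerisation at C10). On mechanism the chosen plan is better, since it never closes a medium ring. On C8 control the two are equal. Step economy is equal or slightly better for the alternative if the cyclisation works.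

Alternative 3: enone–cyclobutene photocycloaddition, then cyclobutane cleavage.
- Cut: C1–C10 and C4–C5 are formed by [2+2]; the cyclobutane bonds C1–C4 and C5–C10 are broken later to open the ten-membered ring.
- Forward key step: irradiation of enone A4 with cyclobutene A5 gives the cis-anti-cis tricycle A6.
- In favour: two simple partners, both methyls real, the C6 ketone and C8 oxygen in place. The C8 stereocentre of enantiopure A4 could set the absolute configuration.
- Against here: head-to-head versus head-to-tail orientation between two trisubstituted partners is uncertain. The olefin geometry from the cyclobutane cleavage is hard to control (Z is needed at C4=C5). C10 arises only on enol ether protonation in a flexible ring, and the C4 oxygen and the C7 substituent are still missing.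
- Comparison: on structure the alternative is better (no sacrificial carbon, and absolute control without a resolution). On mechanism the chosen plan is better, because a thermal, suprafacial cycloaddition that locks C4 against C9 is more predictable. The ring is reached in fewer steps (better), but the C4–C7 functionalisation afterwards is at least as long, so the overall count is about equal.

Key step: step 3

Remark: germacrane locants are used throughout (ring C1–C10, C14 on C10, C15 on C4, C11–C13 the lactone carbons); "C15 face" means the face of the C5–C8 unit that carried the carbonyl bridge.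

Remark: the exo transition state with the Z enol ether places the C10 methyl cis to H9 (C10 R with C4 S, C9 R), whereas the target needs the C10 epimer; 6 is therefore drawn as the exo adduct and C10 is inverted in step 5.

Remark: a tert-butyldimethylsilyl group replaces trimethylsilyl on the diene for stability; 6–9 are racemic (one enantiomer drawn) and the material is a single enantiomer from 10 on; the acetal carbon in 14–19 and 22–27 and C8 in 15–17 are not stereodefined and are carried as mixtures.

## Route

Step 1
Reactants: 1 tropolone; 2 4-methoxybenzyl chloride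
Product: 3 2-(4-methoxybenzyloxy)cyclohepta-2,4,6-trien-1-one
Conditions: K2CO3, Bu4NI (cat.), DMF, 60 °C
Reagents that add atoms: none
Why: Williamson O-alkylation of the acidic tropolone; the symmetrical tropolonate can give only one ether.

Step 2
Reactants: 4 pent-1-en-3-one
Product: 5 (Z)-3-(tert-butyldimethylsilyloxy)penta-1,3-diene
Conditions: tBuMe2SiOTf, Et3N, Et2O, 0 → 20 °C
Reagents that add atoms: tert-butyldimethylsilyl trifluoromethanesulfonate, CC(C)(C)[Si](C)(C)OS(=O)(=O)C(F)(F)F
Why: Soft enolisation of the ethyl ketone with a silyl triflate and an amine should give the Z silyl dienol ether, whose methyl is trans to the vinyl group (outside position of the s-cis diene).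

Step 3
Reactants: 3 2-(4-methoxybenzyloxy)cyclohepta-2,4,6-trien-1-one; 5 (Z)-3-(tert-butyldimethylsilyloxy)penta-1,3-diene
Product: 6 rac-(1S,6R,7R)-8-(tert-butyldimethylsilyloxy)-1-(4-methoxybenzyloxy)-7-methylbicyclo[4.4.1]undeca-2,4,8-trien-11-one
Conditions: ZnCl2 (0.3 equiv), CH2Cl2, −20 → 20 °C
Reagents that add atoms: none
Why: A thermally allowed ten-electron [6+4] cycloaddition, suprafacial on both partners and assisted by a Lewis acid held between the tropone carbonyl and ether oxygens, joins the tropone α-carbons (C4, C9) to the diene termini (C3, C10), with the C9–C10 bond leading. The closest known reaction type is the exo-selective [6+4] cycloaddition of tropones with 1,3-dienes, including Lewis-acid-accelerated additions of 2-silyloxydienes. The new seven-membered ring (C15, C4, C3, C2, C1, C10, C9) is closed by the cycloaddition itself, both σ bonds forming on one face of the tropone, so the ten-membered perimeter arises without any medium-ring cyclisation. C4 and C9 are set cis by suprafaciality on the tropone, and C10 is set by the exo transition state together with the Z enol ether geometry, which leaves the methyl cis to H9 and away from the C5–C8 diene. Regioselectivity (nucleophilic C10 to the unsubstituted C9, C3 to the alkoxy-bearing C4) should follow from the enol ether polarisation and from the donor and steric effect of the ether on C4. Periselectivity over [4+2] and [8+2] modes rests on the known exo [6+4] preference of tropone with s-cis-biased 2-oxygenated dienes. No absolute control is attempted here: 6 is racemic and is resolved in step 6.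

Step 4
Reactants: 6 rac-(1S,6R,7R)-8-(tert-butyldimethylsilyloxy)-1-(4-methoxybenzyloxy)-7-methylbicyclo[4.4.1]undeca-2,4,8-trien-11-one
Product: 7 rac-(1R,2R,6S)-6-(4-methoxybenzyloxy)-2-methylbicyclo[4.4.1]undeca-7,9-diene-3,11-dione
Conditions: HCl (1 M aq.), THF, 0 °C
Reagents that add atoms: none
Why: Hydrolysis of the silyl enol ether by protonation at C2; C10 is not touched, and the non-enolisable bridging ketone and the tertiary benzylic ether should survive brief cold acid.

Step 5
Reactants: 7 rac-(1R,2R,6S)-6-(4-methoxybenzyloxy)-2-methylbicyclo[4.4.1]undeca-7,9-diene-3,11-dione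
Product: 9 rac-(1R,2S,6S)-6-(4-methoxybenzyloxy)-2-methylbicyclo[4.4.1]undeca-7,9-diene-3,11-dione, via lithium enolate 8 (not isolated)
Conditions: LiN(SiMe3)2 (0.95 equiv), THF, −78 → 0 °C; then inverse quench into AcOH, THF, −78 °C
Reagents that add atoms: none
Why: Enolate equilibration by proton transfer with the slight excess of ketone should favour the more substituted C1–C10 enolate; irreversible kinetic protonation then occurs on the enolate face that carries only H9, because the other face is flanked by C8 and C15, and this places the methyl cis to the C5–C8 bridge as the target requires. Material protonated at C2 returns 7, which is separated and recycled.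

Step 6
Reactants: 9 rac-(1R,2S,6S)-6-(4-methoxybenzyloxy)-2-methylbicyclo[4.4.1]undeca-7,9-diene-3,11-dione
Product: 10 (1R,2S,6S)-6-(4-methoxybenzyloxy)-2-methylbicyclo[4.4.1]undeca-7,9-diene-3,11-dione 3-ketal of (2R,3R)-butane-2,3-diol
Conditions: (2R,3R)-butane-2,3-diol, iPrOSiMe3, Me3SiOTf (cat.), CH2Cl2, −20 °C; chromatographic separation from the diastereomeric ketal
Reagents that add atoms: (2R,3R)-butane-2,3-diol, C[C@@H](O)[C@@H](C)O
Why: Aprotic, kinetically controlled ketalisation takes the unhindered C1 ketone and leaves the doubly α-branched bridging ketone. The C2-symmetric diol turns the two enantiomers of 9 into separable diastereomers (classical resolution through a covalent derivative), and the ketal shields C10 from later epimerisation; the diastereomer with C4 S, C9 R, C10 S is carried on.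

Step 7
Reactants: 10 (1R,2S,6S)-6-(4-methoxybenzyloxy)-2-methylbicyclo[4.4.1]undeca-7,9-diene-3,11-dione 3-ketal of (2R,3R)-butane-2,3-diol
Product: 11 5,8-endoperoxide of 10
Conditions: O2, tetraphenylporphyrin (cat.), visible light, CH2Cl2, −30 °C
Reagents that add atoms: dioxygen, O=O
Why: Singlet-oxygen [4+2] cycloaddition to the cyclic 1,3-diene; it should occur on the diene face next to the small C15 carbonyl bridge, since the other face is covered by C3, C10, the inward C10 methyl and the ketal, so both new C–O bonds (C5, C8) are cis to C15.

Step 8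
Reactants: 11 5,8-endoperoxide of 10
Product: 13 methyl (4S,5S,6Z,10S)-5-hydroxy-4-(4-methoxybenzyloxy)-10-methyl-8-oxocyclodec-6-ene-4-carboxylate 1-ketal, via bridged hydroxy enone 12 (not isolated)
Conditions: Et3N (0.5 equiv), CH2Cl2, 0 → 20 °C; then NaOMe (0.3 equiv), MeOH, 0 °C
Reagents that add atoms: methanol, CO
Why: Kornblum–DeLaMare rearrangement (the base removes H8, which has a tertiary, not a quaternary, neighbour) gives the C8 ketone and the C5 carbinol. C8 and C15 then flank C9 as a β-diketone that cannot enolise at the bridgehead, so methoxide adds to the bridging ketone and retro-Claisen cleavage of C15–C9 releases the enone dienolate, which opens the ten-membered ring and leaves C15 as the ester on C4.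

Step 9
Reactants: 13 methyl (4S,5S,6Z,10S)-5-hydroxy-4-(4-methoxybenzyloxy)-10-methyl-8-oxocyclodec-6-ene-4-carboxylate 1-ketal
Product: 14 methyl (4S,5S,6Z,10S)-4,5-(4-methoxybenzylidenedioxy)-10-methyl-8-oxocyclodec-6-ene-4-carboxylate 1-ketal
Conditions: DDQ (1.2 equiv), 4 Å molecular sieves, CH2Cl2, 0 °C
Reagents that add atoms: none
Why: Under anhydrous conditions the oxocarbenium ion formed by benzylic oxidation of the 4-methoxybenzyl ether is trapped by the neighbouring C5 hydroxyl, so the ether becomes a 4-methoxybenzylidene acetal that protects both O4 and O5 (oxidative acetal formation from a 4-methoxybenzyl ether).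

Step 10
Reactants: 14 methyl (4S,5S,6Z,10S)-4,5-(4-methoxybenzylidenedioxy)-10-methyl-8-oxocyclodec-6-ene-4-carboxylate 1-ketal
Product: 15 (4R,5S,6Z,10S)-4-(hydroxymethyl)-4,5-(4-methoxybenzylidenedioxy)-10-methylcyclodec-6-en-8-ol 1-ketal
Conditions: LiAlH4, THF, 0 °C
Reagents that add atoms: none
Why: Hydride reduction of the ester to the primary alcohol with concomitant 1,2-reduction of the enone; the C8 carbinol is only a placeholder that is reoxidised in step 13, and both acetals are inert.

Step 11
Reactants: 15 (4R,5S,6Z,10S)-4-(hydroxymethyl)-4,5-(4-methoxybenzylidenedioxy)-10-methylcyclodec-6-en-8-ol 1-ketal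
Product: 16 C15 4-methylbenzenesulfonate of 15
Conditions: TsCl, pyridine, CH2Cl2, 0 °C
Reagents that add atoms: 4-methylbenzenesulfonyl chloride, Cc1ccc(cc1)S(Cl)(=O)=O
Why: Sulfonylation of the primary hydroxyl should be much faster than that of the secondary allylic one.

Step 12
Reactants: 16 C15 4-methylbenzenesulfonate of 15
Product: 17 (4S,5S,6Z,10S)-4,5-(4-methoxybenzylidenedioxy)-4,10-dimethylcyclodec-6-en-8-ol 1-ketal
Conditions: LiBHEt3 (excess), THF, 0 → 65 °C
Reagents that add atoms: none
Why: SN2 displacement of the sulfonate by LiBHEt3, a hydride donor strong enough for neopentyl-type sulfonates, turns the former bridge carbon C15 into the C4 methyl; O4 and O5 are tied up in the acetal and cannot close an oxetane or an epoxide.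

Step 13
Reactants: 17 (4S,5S,6Z,10S)-4,5-(4-methoxybenzylidenedioxy)-4,10-dimethylcyclodec-6-en-8-ol 1-ketal
Product: 18 (4S,5S,6Z,10S)-4,5-(4-methoxybenzylidenedioxy)-4,10-dimethylcyclodec-6-en-8-one 1-ketal
Conditions: Dess–Martin periodinane, NaHCO3, CH2Cl2, 0 → 20 °C
Reagents that add atoms: none
Why: Oxidation of the only free hydroxyl back to the C8 ketone converges both C8 epimers on one cis-enone.

Step 14
Reactants: 18 (4S,5S,6Z,10S)-4,5-(4-methoxybenzylidenedioxy)-4,10-dimethylcyclodec-6-en-8-one 1-ketal
Product: 19 7-iodo derivative of 18
Conditions: I2, pyridine, CH2Cl2, 0 → 20 °C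
Reagents that add atoms: iodine, II
Why: α-Iodination of the enone by conjugate addition of pyridine at C6, iodination of the enolate at C7 and elimination; this provides the handle for the C7–C11 bond.

Step 15
Reactants: 20 methyl propiolate
Product: 21 methyl 2-(tributylstannyl)acrylate
Conditions: Bu3SnH, Pd(PPh3)4 (2 mol %), THF, 0 → 20 °C
Reagents that add atoms: tributyltin hydride, CCCC[SnH](CCCC)CCCC
Why: Palladium-catalysed syn-hydrostannation of the alkynoate places tin on the α-carbon and gives the C11–C12–C13 building block.

Step 16
Reactants: 19 7-iodo derivative of 18; 21 methyl 2-(tributylstannyl)acrylate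
Product: 22 methyl 2-[(4S,5S,6Z,10S)-4,5-(4-methoxybenzylidenedioxy)-4,10-dimethyl-8-oxocyclodec-6-en-7-yl]acrylate 1-ketal
Conditions: Pd2(dba)3 (5 mol %), AsPh3, CuI, DMF, 20 °C
Reagents that add atoms: none
Why: Stille coupling of the α-iodoenone with the α-stannylacrylate forms C7–C11 with retention of the ring olefin geometry; CuI speeds transmetalation between two hindered partners.

Step 17
Reactants: 22 methyl 2-[(4S,5S,6Z,10S)-4,5-(4-methoxybenzylidenedioxy)-4,10-dimethyl-8-oxocyclodec-6-en-7-yl]acrylate 1-ketal
Product: 23 6,7-epoxide of 22
Conditions: tBuOOH, DBU, CH2Cl2, 0 °C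
Reagents that add atoms: tert-butyl hydroperoxide, CC(C)(C)OO
Why: Weitz–Scheffer epoxidation: the peroxide anion should add to C6, the β-carbon of the ketone-activated olefin, in preference to the acrylate terminus. It approaches anti to the quaternary C4 with C5–H eclipsing the olefin, and the enolate closes on the same face, which sets C6 as in the lactone carbinol.

Step 18
Reactants: 23 6,7-epoxide of 22
Product: 24 8-hydroxy compound from 23
Conditions: Zn(BH4)2, Et2O, −20 °C
Reagents that add atoms: none
Why: Chelation-controlled reduction of the α,β-epoxy ketone: zinc bridges the carbonyl and epoxide oxygens and hydride enters from the side away from the epoxide carbon C6, which should give the C8 carbinol cis to the epoxide oxygen, the configuration of the target. Esters are not reduced, and any C8 epimer is returned to 23 by oxidation.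

Step 19
Reactants: 24 8-hydroxy compound from 23
Product: 25 8-(3-methylbut-2-enoate) of 24
Conditions: 3-methylbut-2-enoyl chloride, pyridine, DMAP (cat.), CH2Cl2, −20 → 0 °C
Reagents that add atoms: 3-methylbut-2-enoyl chloride, CC(C)=CC(Cl)=O
Why: Acylation of the only hydroxyl with retention at C8; pyridine in place of a trialkylamine limits vinylketene formation and deconjugation of the acyl group.

Step 20
Reactants: 25 8-(3-methylbut-2-enoate) of 24
Product: 27 (4S,5S,6R,8R,10S)-13-acetoxy-4,5-(4-methoxybenzylidenedioxy)-8-(3-methylbut-2-enoyloxy)germacr-7(11)-en-6,12-olide 1-ketal, via hydroxy ester 26 (not isolated)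
Conditions: Pd(PPh3)4 (5 mol %), AcOH (3 equiv), THF, 0 → 40 °C
Reagents that add atoms: acetic acid, CC(O)=O
Why: Zerovalent palladium ionises the allylic C7–O bond of the vinyl epoxide and acetate attacks the unhindered C13 terminus of the π-allyl complex (Tsuji–Trost 1,4-addition of a carboxylic acid to a vinyl epoxide). This creates C7=C11 and the C13 acetate, while the untouched C6 oxygen lactonises onto the methyl ester. Reversible ionisation of the new allylic acetate should funnel both olefin isomers into the one that can lactonise.

Step 21
Reactants: 27 (4S,5S,6R,8R,10S)-13-acetoxy-4,5-(4-methoxybenzylidenedioxy)-8-(3-methylbut-2-enoyloxy)germacr-7(11)-en-6,12-olide 1-ketal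
Product: 28 (4S,5S,6R,8R,10S)-13-acetoxy-4,5-dihydroxy-8-(3-methylbut-2-enoyloxy)-1-oxogermacr-7(11)-en-6,12-olide
Conditions: HCl (1 M aq.), THF, 20 °C
Reagents that add atoms: water, O
Why: Acid hydrolysis of the 4-methoxybenzylidene acetal and of the C1 ketal in one operation; acetal hydrolysis should be much faster than acid-catalysed enolisation, so C10 is retained, and the allylic esters tolerate dilute acid.

Step 22
Reactants: 28 (4S,5S,6R,8R,10S)-13-acetoxy-4,5-dihydroxy-8-(3-methylbut-2-enoyloxy)-1-oxogermacr-7(11)-en-6,12-olide
Product: 30 (4S,5R,6R,8R,10S)-13-acetoxy-4,5-epoxy-8-(3-methylbut-2-enoyloxy)-1-oxogermacr-7(11)-en-6,12-olide, via C5 methanesulfonate 29 (not isolated)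
Conditions: MsCl, Et3N, CH2Cl2, −30 °C; then KN(SiMe3)2 (1.0 equiv), THF, −78 °C
Reagents that add atoms: none
Why: Mesylation of the only secondary hydroxyl, then O-deprotonation of the tertiary C4 hydroxyl and 3-exo-tet displacement with inversion at C5 gives the cis-4,5-epoxide. Kinetic O–H deprotonation by one equivalent of a hindered base at low temperature is meant to outrun removal of the γ-proton H6.

## Compound list

1 | tropolone (2-hydroxycyclohepta-2,4,6-trien-1-one) | O=C1C=CC=CC=C1O | starting material
2 | 4-methoxybenzyl chloride | COc1ccc(CCl)cc1 | starting material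
3 | 2-(4-methoxybenzyloxy)cyclohepta-2,4,6-trien-1-one | O=C1C=CC=CC=C1OCc1ccc(OC)cc1 | intermediate
4 | pent-1-en-3-one | CCC(=O)C=C | starting material
5 | (Z)-3-(tert-butyldimethylsilyloxy)penta-1,3-diene | C=C/C(O[Si](C)(C)C(C)(C)C)=C/C | intermediate
6 | rac-(1S,6R,7R)-8-(tert-butyldimethylsilyloxy)-1-(4-methoxybenzyloxy)-7-methylbicyclo[4.4.1]undeca-2,4,8-trien-11-one (exo adduct; racemic, one enantiomer drawn) | O=C1[C@@]2(OCc3ccc(OC)cc3)C=CC=C[C@@H]1[C@@H](C)C(O[Si](C)(C)C(C)(C)C)=CC2 | intermediate
7 | rac-(1R,2R,6S)-6-(4-methoxybenzyloxy)-2-methylbicyclo[4.4.1]undeca-7,9-diene-3,11-dione (racemic, one enantiomer drawn) | O=C1[C@@]2(OCc3ccc(OC)cc3)C=CC=C[C@@H]1[C@@H](C)C(=O)CC2 | intermediate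
8 | lithium enolate of 7 across germacrane C1–C10 (racemic) | O=C1[C@@]2(OCc3ccc(OC)cc3)C=CC=C[C@@H]1C(C)=C(O[Li])CC2 | intermediate (not isolated)
9 | rac-(1R,2S,6S)-6-(4-methoxybenzyloxy)-2-methylbicyclo[4.4.1]undeca-7,9-diene-3,11-dione (C10 epimer of 7; racemic, one enantiomer drawn) | O=C1[C@@]2(OCc3ccc(OC)cc3)C=CC=C[C@@H]1[C@H](C)C(=O)CC2 | intermediate
10 | (1R,2S,6S)-6-(4-methoxybenzyloxy)-2-methylbicyclo[4.4.1]undeca-7,9-diene-3,11-dione 3-ketal of (2R,3R)-butane-2,3-diol (spiro (4R,5R)-4,5-dimethyl-1,3-dioxolane at germacrane C1) | O=C1[C@@]2(OCc3ccc(OC)cc3)C=CC=C[C@@H]1[C@H](C)C4(O[C@H](C)[C@@H](C)O4)CC2 | intermediate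
11 | 5,8-endoperoxide of 10 (O–O bridge from C5 to C8 on the C15 face, C6=C7 olefin) | O=C1[C@@]2(OCc5ccc(OC)cc5)[C@@H]3C=C[C@@H](OO3)[C@@H]1[C@H](C)C4(O[C@H](C)[C@@H](C)O4)CC2 | intermediate
12 | bridged hydroxy enone: C5 hydroxyl on the C15 face, C6=C7, C8 and C15 ketones flanking C9–H | O=C1[C@@]2(OCc5ccc(OC)cc5)[C@@H](O)C=CC(=O)[C@@H]1[C@H](C)C4(O[C@H](C)[C@@H](C)O4)CC2 | intermediate (not isolated)
13 | methyl (4S,5S,6Z,10S)-5-hydroxy-4-(4-methoxybenzyloxy)-10-methyl-8-oxocyclodec-6-ene-4-carboxylate, 1-ketal of (2R,3R)-butane-2,3-diol (ester carbon = C15) | COC(=O)[C@@]1(OCc5ccc(OC)cc5)[C@@H](O)/C=C\C(=O)C[C@H](C)C4(O[C@H](C)[C@@H](C)O4)CC1 | intermediate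
14 | methyl (4S,5S,6Z,10S)-4,5-(4-methoxybenzylidenedioxy)-10-methyl-8-oxocyclodec-6-ene-4-carboxylate, 1-ketal (acetal carbon not stereodefined) | COC(=O)[C@]13OC(c5ccc(OC)cc5)O[C@H]3/C=C\C(=O)C[C@H](C)C4(O[C@H](C)[C@@H](C)O4)CC1 | intermediate
15 | (4R,5S,6Z,10S)-4-(hydroxymethyl)-4,5-(4-methoxybenzylidenedioxy)-10-methylcyclodec-6-en-8-ol, 1-ketal (acetal carbon and C8 not stereodefined) | OC[C@]13OC(c5ccc(OC)cc5)O[C@H]3/C=C\C(O)C[C@H](C)C4(O[C@H](C)[C@@H](C)O4)CC1 | intermediate
16 | C15 4-methylbenzenesulfonate of 15 | Cc6ccc(cc6)S(=O)(=O)OC[C@]13OC(c5ccc(OC)cc5)O[C@H]3/C=C\C(O)C[C@H](C)C4(O[C@H](C)[C@@H](C)O4)CC1 | intermediate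
17 | (4S,5S,6Z,10S)-4,5-(4-methoxybenzylidenedioxy)-4,10-dimethylcyclodec-6-en-8-ol, 1-ketal (acetal carbon and C8 not stereodefined) | C[C@]13OC(c5ccc(OC)cc5)O[C@H]3/C=C\C(O)C[C@H](C)C4(O[C@H](C)[C@@H](C)O4)CC1 | intermediate
18 | (4S,5S,6Z,10S)-4,5-(4-methoxybenzylidenedioxy)-4,10-dimethylcyclodec-6-en-8-one, 1-ketal | C[C@]13OC(c5ccc(OC)cc5)O[C@H]3/C=C\C(=O)C[C@H](C)C4(O[C@H](C)[C@@H](C)O4)CC1 | intermediate
19 | 7-iodo derivative of 18 (ring-cis olefin retained) | C[C@]13OC(c5ccc(OC)cc5)O[C@H]3/C=C(I)\C(=O)C[C@H](C)C4(O[C@H](C)[C@@H](C)O4)CC1 | intermediate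
20 | methyl propiolate | COC(=O)C#C | starting material
21 | methyl 2-(tributylstannyl)acrylate | COC(=O)C(=C)[Sn](CCCC)(CCCC)CCCC | intermediate
22 | methyl 2-[(4S,5S,6Z,10S)-4,5-(4-methoxybenzylidenedioxy)-4,10-dimethyl-8-oxocyclodec-6-en-7-yl]acrylate, 1-ketal | C[C@]13OC(c5ccc(OC)cc5)O[C@H]3/C=C(C(=C)C(=O)OC)\C(=O)C[C@H](C)C4(O[C@H](C)[C@@H](C)O4)CC1 | intermediate
23 | 6,7-epoxide of 22 (epoxide oxygen on the face opposite to the C5 oxygen; acrylate on C7) | C[C@]13OC(c5ccc(OC)cc5)O[C@H]3[C@@H]6O[C@]6(C(=C)C(=O)OC)C(=O)C[C@H](C)C4(O[C@H](C)[C@@H](C)O4)CC1 | intermediate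
24 | 8-hydroxy compound from 23 (C8 hydroxyl cis to the epoxide oxygen) | C[C@]13OC(c5ccc(OC)cc5)O[C@H]3[C@@H]6O[C@]6(C(=C)C(=O)OC)[C@H](O)C[C@H](C)C4(O[C@H](C)[C@@H](C)O4)CC1 | intermediate
25 | 8-(3-methylbut-2-enoate) of 24 | C[C@]13OC(c5ccc(OC)cc5)O[C@H]3[C@@H]6O[C@]6(C(=C)C(=O)OC)[C@H](OC(=O)C=C(C)C)C[C@H](C)C4(O[C@H](C)[C@@H](C)O4)CC1 | intermediate
26 | hydroxy ester: C6 hydroxyl, C7=C11 with the methyl ester cis to C6, acetoxymethyl on C11, C8 senecioate | C[C@]13OC(c5ccc(OC)cc5)O[C@H]3[C@H](O)/C(=C(/COC(C)=O)C(=O)OC)[C@H](OC(=O)C=C(C)C)C[C@H](C)C4(O[C@H](C)[C@@H](C)O4)CC1 | intermediate (not isolated)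
27 | (4S,5S,6R,8R,10S)-13-acetoxy-4,5-(4-methoxybenzylidenedioxy)-8-(3-methylbut-2-enoyloxy)germacr-7(11)-en-6,12-olide, 1-ketal of (2R,3R)-butane-2,3-diol | C[C@]13OC(c5ccc(OC)cc5)O[C@H]3[C@@H]6OC(=O)C(COC(C)=O)=C6[C@H](OC(=O)C=C(C)C)C[C@H](C)C4(O[C@H](C)[C@@H](C)O4)CC1 | intermediate
28 | (4S,5S,6R,8R,10S)-13-acetoxy-4,5-dihydroxy-8-(3-methylbut-2-enoyloxy)-1-oxogermacr-7(11)-en-6,12-olide | C[C@@]1(O)[C@@H](O)[C@@H]6OC(=O)C(COC(C)=O)=C6[C@H](OC(=O)C=C(C)C)C[C@H](C)C(=O)CC1 | intermediate
29 | 5-methanesulfonate of 28 | C[C@@]1(O)[C@@H](OS(C)(=O)=O)[C@@H]6OC(=O)C(COC(C)=O)=C6[C@H](OC(=O)C=C(C)C)C[C@H](C)C(=O)CC1 | intermediate (not isolated)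
30 | (4S,5R,6R,8R,10S)-13-acetoxy-4,5-epoxy-8-(3-methylbut-2-enoyloxy)-1-oxogermacr-7(11)-en-6,12-olide | CC(=O)OCC1=C2[C@@H](OC1=O)[C@H]1O[C@@]1(C)CCC(=O)[C@@H](C)C[C@H]2OC(=O)C=C(C)C | target

## Step count and least certain steps

Total: 22 steps. Longest linear sequence: 20 steps from tropolone (steps 1, 3–14 and 16–22); steps 2 and 15 prepare the two side components.

Step 3 (key step). Most likely to go wrong: loss of peri- and regioselectivity ([4+2] or [8+2] addition, or conjugate addition without closure of the second bond). The alkoxy group makes the tropone less electrophilic and unsymmetrical, and the Lewis acid favours stepwise bond formation. Fallback, from 3 and 5, back at 9: a metal-templated cycloaddition. Compound 3 is complexed with Cr(CO)3(MeCN)3 to tricarbonyl[η6-2-(4-methoxybenzyloxy)tropone]chromium F1 (zerovalent chromium) and irradiated with 5. Templated [6+4] additions take the endo course, so after decomplexation under CO the adduct should be the C10 epimer of 6, rac-(1S,6R,7S)-8-(tert-butyldimethylsilyloxy)-1-(4-methoxybenzyloxy)-7-methylbicyclo[4.4.1]undeca-2,4,8-trien-11-one F2. Hydrolysis as in step 4 then gives 9 directly and step 5 is not needed.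

Step 5. Most likely to go wrong: poor regiocontrol of enolisation (C2 against C10) and incomplete facial selectivity in the protonation, because the enolate mixture is only thermodynamically biased. Fallback, from 6, back at 9: make H10 the only acidic proton. Saegusa–Ito oxidation of 6 (Pd(OAc)2, MeCN) gives the enone rac-(1R,2R,6R)-6-(4-methoxybenzyloxy)-2-methylbicyclo[4.4.1]undeca-4,7,9-triene-3,11-dione F3. Deprotonation with LiN(SiMe3)2 and kinetic protonation as in step 5 gives its C10 epimer rac-(1R,2S,6R)-6-(4-methoxybenzyloxy)-2-methylbicyclo[4.4.1]undeca-4,7,9-triene-3,11-dione F4, and conjugate reduction with [(Ph3P)CuH]6 returns 9.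

Step 8. Most likely to go wrong: abstraction of H5 in place of H8 in the Kornblum–DeLaMare step, since both protons lie on the crowded face of the bicycle; this would put the ketone at C5 and block the retro-Claisen cleavage. Fallback, from 11, back at 13: reductive cleavage of the O–O bond with thiourea in MeOH gives the 5,8-cis-diol of the bicycle F5, whose hydroxyls lie on the open face. MnO2 then oxidises the less hindered allylic C8 carbinol (the C5 carbinol has a quaternary neighbour) to 12, and NaOMe in MeOH gives 13.

Step 17. Most likely to go wrong: peroxide addition at the acrylate terminus C13 in place of C6, or attack on the wrong face, because two acceptor olefins compete in a cross-conjugated system. Fallback, from 22, back at 24: reverse the order and epoxidise electrophilically under hydroxyl direction. Luche reduction (NaBH4, CeCl3·7H2O, MeOH, −78 °C) gives the C8 carbinol of 22 F6 (the epimer shown; the other is returned to 22 with MnO2). VO(acac)2 and tBuOOH then epoxidise only the allylic-alcohol olefin, syn to the carbinol, to give 24.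

Step 20. Most likely to go wrong: ionisation of the allylic esters of the product, or formation of the olefin isomer that cannot lactonise, because three allylic C–O bonds surround the new olefin. Fallback, from 25, back at 27: a polar SN2' opening with halide. LiBr and AcOH in THF add bromide to C13 with opening of the epoxide and lactonisation to the 13-bromo analogue of 27 F7. KOAc with 18-crown-6 in MeCN then displaces bromide to give 27.

Step 22. Most likely to go wrong: base-induced elimination, in which removal of the acidic γ-proton H6 of the butenolide is followed by loss of the C5 mesylate, in competition with epoxide closure. Fallback, from 28, back at 30: neutral cyclodehydration of the 4,5-diol under Mitsunobu conditions (PPh3, DIAD, toluene, 0 → 60 °C). The secondary C5 oxygen is activated as the oxyphosphonium ion and displaced by the tertiary hydroxyl with the same inversion; no new compound is involved (F0).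

## Further compounds

F1 | step 3 | tricarbonyl[η6-2-(4-methoxybenzyloxy)tropone]chromium | O=C1C=CC=CC=C1OCc1ccc(OC)cc1.[Cr].[C-]#[O+].[C-]#[O+].[C-]#[O+]
F2 | step 3 | rac-(1S,6R,7S)-8-(tert-butyldimethylsilyloxy)-1-(4-methoxybenzyloxy)-7-methylbicyclo[4.4.1]undeca-2,4,8-trien-11-one | O=C1[C@@]2(OCc3ccc(OC)cc3)C=CC=C[C@@H]1[C@H](C)C(O[Si](C)(C)C(C)(C)C)=CC2
F3 | step 5 | rac-(1R,2R,6R)-6-(4-methoxybenzyloxy)-2-methylbicyclo[4.4.1]undeca-4,7,9-triene-3,11-dione | O=C1[C@@]2(OCc3ccc(OC)cc3)C=CC=C[C@@H]1[C@@H](C)C(=O)C=C2
F4 | step 5 | rac-(1R,2S,6R)-6-(4-methoxybenzyloxy)-2-methylbicyclo[4.4.1]undeca-4,7,9-triene-3,11-dione | O=C1[C@@]2(OCc3ccc(OC)cc3)C=CC=C[C@@H]1[C@H](C)C(=O)C=C2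
F5 | step 8 | 5,8-cis-diol of the bicycle (both hydroxyls on the C15 face, C6=C7 olefin, C1 ketal) | O=C1[C@@]2(OCc5ccc(OC)cc5)[C@@H](O)C=C[C@@H](O)[C@@H]1[C@H](C)C4(O[C@H](C)[C@@H](C)O4)CC2
F6 | step 17 | C8 carbinol of 22 (hydroxyl on the face opposite to the C5 oxygen) | C[C@]13OC(c5ccc(OC)cc5)O[C@H]3/C=C(C(=C)C(=O)OC)\[C@H](O)C[C@H](C)C4(O[C@H](C)[C@@H](C)O4)CC1
F7 | step 20 | 13-bromo analogue of 27 | C[C@]13OC(c5ccc(OC)cc5)O[C@H]3[C@@H]6OC(=O)C(CBr)=C6[C@H](OC(=O)C=C(C)C)C[C@H](C)C4(O[C@H](C)[C@@H](C)O4)CC1
F0 | step 22 | none | none
A1 | alternative 1 | (Z)-cyclodec-4-en-8-one with C6 tert-butyldimethylsilyl ether, C1 dioxolane and C10 methyl | C1[C@@H](O[Si](C)(C)C(C)(C)C)/C=C(C)\CCC2(OCCO2)[C@@H](C)CC1=O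
A2 | alternative 2 | open-chain nitrile oxide with C6=C7 vinyl group, 4,5-epoxide and C1 dimethyl ketal | C=C[C@H]1O[C@@]1(C)CCC(OC)(OC)[C@@H](C)CC#[N+][O-]
A3 | alternative 2 | isoxazoline-bridged ten-membered carbocycle | C1[C@@H]2[C@H]3O[C@@]3(C)CCC(OC)(OC)[C@@H](C)CC1=NO2
A4 | alternative 3 | (R)-5-(tert-butyldimethylsilyloxy)-3-methylcyclohex-2-en-1-one | O=C1C[C@H](O[Si](C)(C)C(C)(C)C)CC(C)=C1
A5 | alternative 3 | 1-methyl-2-(trimethylsilyloxy)cyclobutene | CC1=C(O[Si](C)(C)C)CC1
A6 | alternative 3 | cis-anti-cis tricyclic cyclobutane photoadduct | O=C1C[C@H](O[Si](C)(C)C(C)(C)C)C[C@]2(C)[C@H]1[C@@]3(C)CC[C@@]23O[Si](C)(C)C
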